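The cyclohexane ring is disconnected at C1–C2 (p-menthane numbering: ring C1–C6, methyl C7 on C1, side chain C8/C9/C10 on C4), the bond that later carries the two ring bromines. C4 is stereogenic only because its ring arms C3–C2 and C5–C6 differ. In an open chain they become an allyl and a 3-methylbut-3-enyl group, so C4 and C8 can be set by acyclic Sharpless epoxide chemistry. Ring-closing metathesis of the resulting (2R,3R)-diene diol 7 closes the six-membered ring and fixes the alkene at C1=C2 in one operation. Anti bromination there and stereoretentive exchange of the 8,9-diol for bromine complete the target.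

Key step: step 4

Remark: the metathesis substrate is a C12 diene diol whose longest chain is a hept-6-ene; only this chain length (allyl plus 3-methylbut-3-enyl on the CH next to the carbinol) closes to a six-membered ring, so it is named as a 2,6-dimethylhept-6-ene-1,2-diol.

Step 1
Reactants: 1 2-methyl-2-vinyloxirane (racemic), 2 vinylmagnesium bromide
Product: 3 (E)-2-methylhexa-2,5-dien-1-ol
Conditions: CuI (10 mol %), THF, −40 °C; then H2O
Reagents that add atoms: none
Why: Copper-catalysed SN2' (1,4) opening of a vinyl oxirane by a Grignard reagent, in which the vinyl group adds to the terminal alkene carbon anti to the breaking C–O bond from the s-trans conformer, which should place CH2OH trans to the new chain (E alkene) and erases the stereocentre of racemic 1; any minor Z or SN2 isomer is to be removed by chromatography.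

Step 2
Reactants: 3 (E)-2-methylhexa-2,5-dien-1-ol
Product: 4 [(2S,3S)-2-methyl-3-(prop-2-en-1-yl)oxiran-2-yl]methanol
Conditions: Ti(OiPr)4 (5 mol %), L-(+)-DIPT (6 mol %), t-BuOOH (2 equiv), 4 Å MS, CH2Cl2, −20 °C
Reagents that add atoms: tert-butyl hydroperoxide, CC(C)(C)OO
Why: Katsuki–Sharpless asymmetric epoxidation, in which the Ti–tartrate complex binds the allylic hydroxyl and, with L-(+)-diisopropyl tartrate, should deliver oxygen to the face that gives the (2S,3S)-oxirane, as for other (E)-2-methylalk-2-en-1-ols, so that both oxirane stereocentres are set by the catalyst and the unactivated terminal alkene is left alone.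

Step 3
Reactants: 4 [(2S,3S)-2-methyl-3-(prop-2-en-1-yl)oxiran-2-yl]methanol, 5 4-bromo-2-methylbut-1-ene
Product: 7 (2R,3R)-2,6-dimethyl-3-(prop-2-en-1-yl)hept-6-ene-1,2-diol, via 3-methylbut-3-enylmagnesium bromide 6 (not isolated)
Conditions: 5, Mg, THF, rt; then CuI (20 mol %), 4 (1 equiv per 3 equiv of 6), THF, −30 → 0 °C; then H2O
Reagents that add atoms: none
Why: Copper-catalysed Grignard opening of a 2,3-epoxy alcohol by SN2, in which the fully substituted C2 cannot be attacked, so the butenyl group should enter at C3 anti to the C–O bond with inversion (3S → 3R, the future C4) while the untouched C2–O bond becomes the (2R) tertiary carbinol (the future C8); the first equivalent of 6 is consumed by the hydroxyl proton.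

Step 4
Reactants: 7 (2R,3R)-2,6-dimethyl-3-(prop-2-en-1-yl)hept-6-ene-1,2-diol
Product: 8 (2R)-2-[(1R)-4-methylcyclohex-3-en-1-yl]propane-1,2-diol [(4R,8R)-p-menth-1-ene-8,9-diol]
Conditions: Grubbs second-generation catalyst (3 mol %), 1,4-benzoquinone (10 mol %), CH2Cl2 (0.01 M), 40 °C
Reagents that add atoms: none
Why: Chauvin mechanism: the Ru methylidene first exchanges with the unhindered allyl terminus (future C2), the resulting alkylidene adds intramolecularly across the 1,1-disubstituted alkene (future C1) to a ruthenacyclobutane, and cycloreversion releases the cyclohexene and Ru=CH2 while ethene leaves the solution. The closest known reaction type is ring-closing metathesis of 2-substituted octa-1,7-dienes to 1-methylcyclohexenes with Ru–NHC catalysts, which tolerate free hydroxyl groups. The six-membered carbocycle closes by intramolecular [2+2]/retro-[2+2] between the two chain termini, forming only the C1=C2 bond. No stereocentre is formed, and C4 and C8 are carried through unchanged because they are remote from the metal-bound carbons. The step needs ring closure over intermolecular cross-metathesis and over allyl-to-propenyl isomerisation, which the 1,7-diene spacing, high dilution, the reluctance of the 1,1-disubstituted alkene to homodimerise and the hydride scavenger should secure. Because the two arms on C4 are constitutionally different in the chain, the alkene can only arise at C1=C2.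

Step 5
Reactants: 8 (2R)-2-[(1R)-4-methylcyclohex-3-en-1-yl]propane-1,2-diol
Product: 10 (2R)-2-methyl-2-[(1R)-4-methylcyclohex-3-en-1-yl]oxirane, via primary monotosylate 9 (not isolated)
Conditions: TsCl (1.1 equiv), pyridine, CH2Cl2, 0 °C; then K2CO3, MeOH, rt
Reagents that add atoms: none
Why: Selective sulfonylation of the primary hydroxyl followed by intramolecular Williamson displacement (3-exo-tet) by the tertiary alkoxide, in which the C8–O bond is never broken, so C8 keeps its configuration.

Step 6
Reactants: 10 (2R)-2-methyl-2-[(1R)-4-methylcyclohex-3-en-1-yl]oxirane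
Product: 11 (2R)-1-bromo-2-[(1R)-4-methylcyclohex-3-en-1-yl]propan-2-ol
Conditions: LiBr (3 equiv), AcOH (3 equiv), THF, rt
Reagents that add atoms: lithium bromide, [Li+].[Br-]
Why: SN2 opening of a terminal 2,2-disubstituted oxirane by bromide under mild Brønsted activation, which should occur at the unhindered CH2 (C9) and leave the C8–O bond and its configuration intact.

Step 7
Reactants: 11 (2R)-1-bromo-2-[(1R)-4-methylcyclohex-3-en-1-yl]propan-2-ol
Product: 12 (2R)-1-bromo-2-[(1R,3S,4S)-3,4-dibromo-4-methylcyclohexyl]propan-2-ol
Conditions: Br2 (1.05 equiv), Bu4NBr (0.2 equiv), CH2Cl2, −78 °C, dark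
Reagents that add atoms: bromine, BrBr
Why: Electrophilic anti addition of bromine through a bromonium ion, where trans-diaxial (Fürst–Plattner) opening on the half-chair that keeps the C4 side chain equatorial should place both bromines axial, that is Br on C1 cis and Br on C2 trans to the side chain (1S,2S), with C4 as the controlling element, and the bromide-rich medium should outrun capture of the bromonium ion by the C8 hydroxyl.

Step 8
Reactants: 12 (2R)-1-bromo-2-[(1R,3S,4S)-3,4-dibromo-4-methylcyclohexyl]propan-2-ol
Product: 13 (1S,2S,4R)-1,2-dibromo-4-[(2R)-1,2-dibromopropan-2-yl]-1-methylcyclohexane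
Conditions: HBr (33 wt % in AcOH, 5 equiv), CH2Cl2, 0 °C
Reagents that add atoms: hydrogen bromide, Br
Why: Acid-mediated substitution of a vicinal bromohydrin with neighbouring-group participation (Winstein–Lucas type), in which the C9 bromine displaces water from C8 from the rear to give the 8,9-bromonium ion and bromide reopens it at the tertiary C8 anti to the bridge, so the two inversions should return Br to the site of the former hydroxyl (retention, 8R) without touching the ring stereocentres.

Compound list
1 | 2-methyl-2-vinyloxirane (racemic) | CC1(CO1)C=C | starting material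
2 | vinylmagnesium bromide | C=C[Mg]Br | starting material
3 | (E)-2-methylhexa-2,5-dien-1-ol | OC/C(C)=C/CC=C | intermediate
4 | [(2S,3S)-2-methyl-3-(prop-2-en-1-yl)oxiran-2-yl]methanol | OC[C@]1(C)O[C@H]1CC=C | intermediate
5 | 4-bromo-2-methylbut-1-ene | CC(=C)CCBr | starting material
6 | (3-methylbut-3-en-1-yl)magnesium bromide | CC(=C)CC[Mg]Br | intermediate
7 | (2R,3R)-2,6-dimethyl-3-(prop-2-en-1-yl)hept-6-ene-1,2-diol | C[C@](O)(CO)[C@@H](CC=C)CCC(C)=C | intermediate
8 | (2R)-2-[(1R)-4-methylcyclohex-3-en-1-yl]propane-1,2-diol [(4R,8R)-p-menth-1-ene-8,9-diol] | C[C@](O)(CO)[C@@H]1CCC(C)=CC1 | intermediate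
9 | (2R)-2-hydroxy-2-[(1R)-4-methylcyclohex-3-en-1-yl]propyl 4-methylbenzenesulfonate | C[C@](O)(COS(=O)(=O)c1ccc(C)cc1)[C@@H]2CCC(C)=CC2 | intermediate
10 | (2R)-2-methyl-2-[(1R)-4-methylcyclohex-3-en-1-yl]oxirane | C[C@]1(CO1)[C@@H]2CCC(C)=CC2 | intermediate
11 | (2R)-1-bromo-2-[(1R)-4-methylcyclohex-3-en-1-yl]propan-2-ol | C[C@](O)(CBr)[C@@H]1CCC(C)=CC1 | intermediate
12 | (2R)-1-bromo-2-[(1R,3S,4S)-3,4-dibromo-4-methylcyclohexyl]propan-2-ol | C[C@](O)(CBr)[C@@H]1CC[C@](C)(Br)[C@@H](Br)C1 | intermediate
13 | (1S,2S,4R)-1,2-dibromo-4-[(2R)-1,2-dibromopropan-2-yl]-1-methylcyclohexane | C[C@](Br)(CBr)[C@@H]1CC[C@](C)(Br)[C@@H](Br)C1 | target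

Total step count: 8. Longest linear sequence: 8 steps (1 → 13; the Grignard reagent 6 is made within step 3).

Steps most likely to fail

Step 8. Ionisation at C8 may run ahead of bromine participation; an open tertiary cation would epimerise C8, eliminate to alkenes that re-add HBr without control, or accept a hydride from C4.

Step 3. Substitution at the neopentyl-type C3 of the magnesium alkoxide may be slow, which would let base-induced β-elimination at the allylic CH2 (oxirane to dienyl diol) or magnesium-halide-promoted opening and rearrangement at C2 compete. The fallback sets out from Grignard reagent 6 and epoxy alcohol 4 and replaces cuprate nucleophilicity by Lewis-acid-assisted alkyl transfer. Three equivalents of 6 and AlCl3 give tris(3-methylbut-3-en-1-yl)alane F1, which binds 4 as its aluminium alkoxide and should deliver the butenyl group to C3 with inversion (organoalane opening of 2,3-epoxy alcohols, a C3-selective known reaction type). Hydrolysis returns to the route at 7.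

Step 7. The C1/C2 bromonium ion may be intercepted by the free C8 hydroxyl (bridged ether formation) in competition with bromide, and some opening may leak to the diequatorial dibromide. The fallback sets out from oxirane 10 and reorders the sequence so that no hydroxyl is present. The alkene is brominated first (Br2, Bu4NBr cat., solid NaHCO3, CH2Cl2, −78 °C) to (2R)-2-[(1R,3S,4S)-3,4-dibromo-4-methylcyclohexyl]-2-methyloxirane F2, and the oxirane is then opened at C9 with LiBr/AcOH as in step 6, which returns to the route at 12.

Further compounds
F1 | step 3 | tris(3-methylbut-3-en-1-yl)alane | CC(=C)CC[Al](CCC(C)=C)CCC(C)=C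
F2 | step 7 | (2R)-2-[(1R,3S,4S)-3,4-dibromo-4-methylcyclohexyl]-2-methyloxirane | C[C@]1(CO1)[C@@H]2CC[C@](C)(Br)[C@@H](Br)C2
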